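Retrosynthetic cuts, in order: first the ketone bond between the vanilloyl carbonyl carbon and C6 of the pyrrole ring; then N7–C6 and C4a–C5 of the pyrrole ring; last C5=C6, which becomes the C=C of a β-nitrostyrene.
Forward: Henry condensation of 4-hydroxybenzaldehyde (1) with nitromethane (2) gives nitrostyrene 3; annulation onto the ready-made pyrimidinedione ring of 6-aminouracil (4), through Michael adduct 5, closes the pyrrole ring (6); O-acetylation gives 7.
The ketone is installed only after ring closure, because an open-chain aryl ketone beside the 6-NH2 group would close a six-membered ring instead: oxidative C–H/C–H union of C6–H of 7 with the formyl C–H of vanillin acetate (8) gives 9, and ammonolysis gives rigidin B (10).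
Enabling feature: C6 is the only C–H carbon of the pyrrole ring and the unsubstituted terminus of the C5=C6 enamine bond; an aroyl radical (the aldehyde carbon with reversed polarity) adding there leaves a C5 radical that is benzylic to the C5 aryl ring and allylic to C4a=C7a of the vinylogous urea N7/N1–C7a=C4a–C4=O, and the 6-aroyl product is a deactivated push-pull pyrrole.
Stereochemistry: the target has no stereocentre; the E alkene of 3 and the racemic centre of 5 disappear on aromatisation.

Key step: step 4

Step 1
Reactants: 1 4-hydroxybenzaldehyde; 2 nitromethane (excess)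
Product: 3 (E)-4-(2-nitrovinyl)phenol
Conditions: NH4OAc (cat.), AcOH, 100 °C
Reagents that add atoms: none
Why: Henry (nitroaldol) condensation with in situ dehydration is the standard entry to β-nitrostyrenes and should give the thermodynamically favoured E alkene.

Step 2
Reactants: 3 (E)-4-(2-nitrovinyl)phenol; 4 6-aminopyrimidine-2,4(1H,3H)-dione (6-aminouracil)
Product: 6 5-(4-hydroxyphenyl)-1H-pyrrolo[2,3-d]pyrimidine-2,4(3H,7H)-dione, via nitroethyl Michael adduct 5 (not isolated)
Conditions: AcOH–H2O (3:1), 100 °C
Reagents that add atoms: none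
Why: Grob–Camenisch-type pyrrole annulation, in which the enaminic C5 of 4 should add to the aryl-bearing carbon of 3 (Michael addition), the 6-NH2 group then attacks the aci-nitro carbon, and loss of water and HNO aromatises the new ring, which places the aryl group at C5 and leaves C6–H free.

Step 3
Reactants: 6 5-(4-hydroxyphenyl)-1H-pyrrolo[2,3-d]pyrimidine-2,4(3H,7H)-dione
Product: 7 4-(2,4-dioxo-2,3,4,7-tetrahydro-1H-pyrrolo[2,3-d]pyrimidin-5-yl)phenyl acetate
Conditions: Ac2O (1.1 equiv), pyridine, DMF, 0 °C to rt
Reagents that add atoms: acetic anhydride, CC(=O)OC(C)=O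
Why: Base-mediated O-acylation (esterification) should be selective because the phenol is by far the most nucleophilic site under pyridine conditions, whereas the pyrrole and imide N–H groups are not acylated without a strong base.

Step 4
Reactants: 7 4-(2,4-dioxo-2,3,4,7-tetrahydro-1H-pyrrolo[2,3-d]pyrimidin-5-yl)phenyl acetate; 8 4-formyl-2-methoxyphenyl acetate (vanillin acetate)
Product: 9 4-[5-(4-acetoxyphenyl)-2,4-dioxo-2,3,4,7-tetrahydro-1H-pyrrolo[2,3-d]pyrimidine-6-carbonyl]-2-methoxyphenyl acetate
Conditions: 8 (3 equiv), t-BuOOH (5.5 M in decane, 3 equiv, slow addition), FeCl2 (10 mol %), DMSO–MeCN (1:2), 80 °C, N2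
Reagents that add atoms: none
Why: Proposed new method: a cross-dehydrogenative C–H acylation in which t-BuO•, formed from t-BuOOH and divalent iron, abstracts the formyl hydrogen of 8 to give a nucleophilic aroyl radical that adds to C6 of 7. The resulting C5 radical is oxidised by trivalent iron (or by t-BuOOH in a chain) and loses the C6 proton, which restores the pyrrole ring and returns divalent iron. The closest known reaction type is the peroxide-mediated oxidative C–H aroylation of electron-rich azoles with aldehydes (imidazo[1,2-a]pyridines and 2H-indazoles at C3, N-directed pyrroles and indoles at C2), which has not been shown on an N-unsubstituted pyrrolo[2,3-d]pyrimidine-2,4-dione. No ring is closed and no stereocentre is formed. The step needs C6 regioselectivity and chemoselectivity against N-acylation and over-oxidation: C5 is blocked by the aryl ring, acyl radicals do not attack N–H bonds or the electron-poor pyrimidinedione ring, both phenols are masked as radical-inert acetates, and the 6-aroyl product is a deactivated push-pull pyrrole that should resist a second oxidation.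

Step 5
Reactants: 9 4-[5-(4-acetoxyphenyl)-2,4-dioxo-2,3,4,7-tetrahydro-1H-pyrrolo[2,3-d]pyrimidine-6-carbonyl]-2-methoxyphenyl acetate
Product: 10 rigidin B, 6-(4-hydroxy-3-methoxybenzoyl)-5-(4-hydroxyphenyl)-1H-pyrrolo[2,3-d]pyrimidine-2,4(3H,7H)-dione
Conditions: NH3 (7 M in MeOH), THF, 0 °C to rt
Reagents that add atoms: none
Why: Ester aminolysis of the two aryl acetates should be fast at room temperature and leave the diaryl ketone, the lactams and the aryl methyl ether untouched.

Compound list
1 | 4-hydroxybenzaldehyde | O=Cc1ccc(O)cc1 | starting material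
2 | nitromethane | C[N+](=O)[O-] | starting material
3 | (E)-4-(2-nitrovinyl)phenol | Oc1ccc(/C=C/[N+](=O)[O-])cc1 | intermediate
4 | 6-aminopyrimidine-2,4(1H,3H)-dione (6-aminouracil) | Nc1cc(=O)[nH]c(=O)[nH]1 | starting material
5 | 6-amino-5-[1-(4-hydroxyphenyl)-2-nitroethyl]pyrimidine-2,4(1H,3H)-dione (racemic nitroethyl Michael adduct) | Nc1[nH]c(=O)[nH]c(=O)c1C(C[N+](=O)[O-])c1ccc(O)cc1 | intermediate
6 | 5-(4-hydroxyphenyl)-1H-pyrrolo[2,3-d]pyrimidine-2,4(3H,7H)-dione | Oc1ccc(-c2c[nH]c3[nH]c(=O)[nH]c(=O)c23)cc1 | intermediate
7 | 4-(2,4-dioxo-2,3,4,7-tetrahydro-1H-pyrrolo[2,3-d]pyrimidin-5-yl)phenyl acetate | CC(=O)Oc1ccc(-c2c[nH]c3[nH]c(=O)[nH]c(=O)c23)cc1 | intermediate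
8 | 4-formyl-2-methoxyphenyl acetate (vanillin acetate) | COc1cc(C=O)ccc1OC(C)=O | starting material
9 | 4-[5-(4-acetoxyphenyl)-2,4-dioxo-2,3,4,7-tetrahydro-1H-pyrrolo[2,3-d]pyrimidine-6-carbonyl]-2-methoxyphenyl acetate | COc1cc(C(=O)c2[nH]c3[nH]c(=O)[nH]c(=O)c3c2-c2ccc(OC(C)=O)cc2)ccc1OC(C)=O | intermediate
10 | rigidin B, 6-(4-hydroxy-3-methoxybenzoyl)-5-(4-hydroxyphenyl)-1H-pyrrolo[2,3-d]pyrimidine-2,4(3H,7H)-dione | COc1cc(C(=O)c2[nH]c3[nH]c(=O)[nH]c(=O)c3c2-c2ccc(O)cc2)ccc1O | target

Total step count: 5. Longest linear sequence: 5 steps (1 → 3 → 6 → 7 → 9 → 10).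

Steps most likely to fail

Step 4 (proposed new method). The peroxide may degrade the electron-rich pyrrole ring oxidatively before the aroyl radical is captured. Alternatively, the polarity-mismatched addition of the nucleophilic aroyl radical to C6 may be so slow that the aldehyde is merely over-oxidised. The fallback uses known chemistry, sets out from 7 and comes back at 9. Commercial 4-acetoxy-3-methoxybenzoic acid is converted with (COCl)2 and catalytic DMF in CH2Cl2 into 4-acetoxy-3-methoxybenzoyl chloride F1. Compound 7 is then acylated at C6 by Friedel–Crafts reaction with F1 and AlCl3 in MeNO2 (0 °C to rt). This normal-polarity electrophilic substitution at the only free pyrrole position should give 9.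

Step 2. The sequence may stall at the Michael-adduct stage through incomplete aci-nitro ring closure and HNO loss, or the nitroalkene may oligomerise on heating. The fallback sets out from 3 and 4 and comes back at 6. The Michael addition is run separately in EtOAc–H2O at 50 °C and adduct 5 is isolated. Its nitronate (aqueous NaOH) is added to cold aqueous H2SO4 (Nef reaction) to unveil 2-(6-amino-2,4-dioxo-1,2,3,4-tetrahydropyrimidin-5-yl)-2-(4-hydroxyphenyl)acetaldehyde F2. In the acid F2 should cyclodehydrate onto the 6-amino group (Paal–Knorr-type enamine condensation) to give 6.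

Step 3. Competing N-acetylation at N7, or incomplete conversion because of poor solubility of 6, may erode the selectivity. The fallback sets out from 3 and comes back at 7; the phenol is protected before the heterocycle is built. Compound 3 with Ac2O and pyridine in CH2Cl2 should give (E)-4-(2-nitrovinyl)phenyl acetate F3. Grob–Camenisch annulation of F3 with 4 in anhydrous AcOH at 100 °C, through 4-[1-(6-amino-2,4-dioxo-1,2,3,4-tetrahydropyrimidin-5-yl)-2-nitroethyl]phenyl acetate F4, should then give 7 directly.

Further compounds
F1 | step 4 | 4-acetoxy-3-methoxybenzoyl chloride | COc1cc(C(Cl)=O)ccc1OC(C)=O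
F2 | step 2 | 2-(6-amino-2,4-dioxo-1,2,3,4-tetrahydropyrimidin-5-yl)-2-(4-hydroxyphenyl)acetaldehyde (racemic) | Nc1[nH]c(=O)[nH]c(=O)c1C(C=O)c1ccc(O)cc1
F3 | step 3 | (E)-4-(2-nitrovinyl)phenyl acetate | CC(=O)Oc1ccc(/C=C/[N+](=O)[O-])cc1
F4 | step 3 | 4-[1-(6-amino-2,4-dioxo-1,2,3,4-tetrahydropyrimidin-5-yl)-2-nitroethyl]phenyl acetate (racemic) | CC(=O)Oc1ccc(C(C[N+](=O)[O-])c2c(N)[nH]c(=O)[nH]c2=O)cc1
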